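**Retrosynthetic overview**

- The strategy rests on C4 of ring C: the carbonyl carbon is a single one-carbon unit between C4a of ring A and C3. Ring C therefore splits into carbon monoxide (C4), an ortho-iodophenol (C4a, C8a, O1, carrying the 5-O/7-OMe pattern) and an arylacetylene (C3, C2, ring B).
- Target ⇐ hydrogenolysis of the 5-O- and 3'-O-benzyl ethers ⇐ sulfation of the only free hydroxyl (3-OH) ⇐ C3 hydroxylation of the flavone (C3–H → C3–Li → C3–B → C3–OH).
- Flavone ⇐ palladium-catalysed carbonylative Sonogashira coupling and 6-endo annulation, forming C4a–C4, C4–C3 and O1–C2. Ring C is the only ring built; rings A and B are bought.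
- Iodophenol ⇐ 5-methoxyresorcinol (bis-MOM ether, lithiation–iodination between the two OMOM groups, deprotection, monobenzylation). Alkyne ⇐ isovanillin (benzylation, Ohira–Bestmann homologation).

Key step: step 7

Remarks on the chemistry: the target is achiral, so no stereocentre has to be set. The target is drawn as the free hydrogen sulfate. Aryl hydrogen sulfates are safer to handle as salts, so 16 and 17 would be carried as triethylammonium salts and the acid form released by a brief cold cation exchange at the very end. Both are written below in the neutral acid form.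

**Route**

Step 1
Reactants: 1 5-methoxyresorcinol
Product: 2 1-methoxy-3,5-bis(methoxymethoxy)benzene
Conditions: NaH (2.4 equiv), MOMCl (2.4 equiv), DMF, 0 °C → rt
Reagents that add atoms: chloromethyl methyl ether, COCCl
Why: Double Williamson-type O-alkylation of the bis-phenoxide with the reactive α-chloro ether should give the bis-acetal, whose MOM groups are the directing groups for step 2.

Step 2
Reactants: 2 1-methoxy-3,5-bis(methoxymethoxy)benzene
Product: 4 2-iodo-5-methoxy-1,3-bis(methoxymethoxy)benzene, via 2-lithio-5-methoxy-1,3-bis(methoxymethoxy)benzene 3 (not isolated)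
Conditions: n-BuLi (1.1 equiv), THF, 0 °C; then I2, −78 °C → rt
Reagents that add atoms: iodine, II
Why: Directed ortho-metalation: the position between the two OMOM groups is flanked by two chelating acetal ethers, which are stronger directors than OMe, so metalation is expected there rather than at the two OMOM/OMe-flanked positions, and iodine quench places the halide para to the methoxy group.

Step 3
Reactants: 4 2-iodo-5-methoxy-1,3-bis(methoxymethoxy)benzene
Product: 5 2-iodo-5-methoxybenzene-1,3-diol
Conditions: conc. HCl (cat.), MeOH, 40 °C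
Reagents that add atoms: none
Why: Acid-catalysed transacetalisation of the aryl MOM ethers to methanol frees both phenols; with dilute acid and no iodide or reductant present the aryl C–I bond should persist.

Step 4
Reactants: 5 2-iodo-5-methoxybenzene-1,3-diol
Product: 6 3-benzyloxy-2-iodo-5-methoxyphenol
Conditions: BnBr (0.95 equiv), K2CO3, acetone, reflux
Reagents that add atoms: benzyl bromide, BrCc1ccccc1
Why: Williamson mono-O-benzylation of a symmetrical diol with the halide limiting is statistical but dependable; the two hydroxyls are equivalent, so only one mono-ether can form, unreacted 5 is recovered and resubmitted, and the bis-ether is removed by chromatography.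

Step 5
Reactants: 7 isovanillin (3-hydroxy-4-methoxybenzaldehyde)
Product: 8 3-benzyloxy-4-methoxybenzaldehyde
Conditions: BnBr, K2CO3, DMF, rt
Reagents that add atoms: benzyl bromide, BrCc1ccccc1
Why: Williamson benzylation of the single phenol; the non-enolisable aldehyde is inert to carbonate.

Step 6
Reactants: 8 3-benzyloxy-4-methoxybenzaldehyde
Product: 9 2-benzyloxy-4-ethynyl-1-methoxybenzene
Conditions: dimethyl (1-diazo-2-oxopropyl)phosphonate, K2CO3, MeOH, rt
Reagents that add atoms: dimethyl (1-diazo-2-oxopropyl)phosphonate, COP(=O)(OC)C(=[N+]=[N-])C(C)=O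
Why: Ohira–Bestmann (Seyferth–Gilbert) homologation: methanolysis of the reagent gives the diazomethylphosphonate anion, which adds to the aldehyde, and loss of phosphate and N2 with 1,2-hydrogen shift gives the terminal alkyne under carbonate conditions that leave the benzyl ether untouched.

Step 7
Reactants: 6 3-benzyloxy-2-iodo-5-methoxyphenol; 9 2-benzyloxy-4-ethynyl-1-methoxybenzene; 10 carbon monoxide
Product: 12 5-benzyloxy-2-(3-benzyloxy-4-methoxyphenyl)-7-methoxychromen-4-one, via ortho-hydroxyaryl ynone 11 (not isolated)
Conditions: PdCl2(dppf) (5 mol%), CO (20 bar), Et2NH, 120 °C, copper-free, autoclave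
Reagents that add atoms: none
Why: Pd(0) inserts into the C–I bond of 6, CO inserts to give the aroyl-palladium, and amine-assisted (copper-free) transfer of the acetylide of 9 followed by reductive elimination gives the ortho-hydroxyaryl ynone 11, which forms C4a–C4 and C4–C3; the phenoxide oxygen then adds to the ynone β-carbon to form O1–C2. The closest known reaction type is the palladium-catalysed carbonylative Sonogashira coupling–annulation of ortho-iodophenols with terminal arylacetylenes to flavones, applied here to a doubly ortho-oxygenated iodide. Ring C closes by 6-endo-dig oxa-Michael addition, the electronically matched mode at the aryl-bearing β-carbon, which secondary-amine media are known to favour over 5-exo closure to the aurone. No stereocentre is formed. The step needs CO insertion to outrun direct alkynylation (which would lead to a 2-arylbenzofuran) and acetylide capture to outrun aminocarbonylation: the two ortho oxygens crowding the aryl–Pd bond slow direct coupling and favour migratory insertion, and CO pressure with omission of copper supports this. The ring A pattern is fixed by the substrate, since only one phenol is free and the iodine lies between it and the benzyloxy group, para to the methoxy group, so only the 5-benzyloxy-7-methoxy flavone can result.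

Step 8
Reactants: 12 5-benzyloxy-2-(3-benzyloxy-4-methoxyphenyl)-7-methoxychromen-4-one
Product: 15 5-benzyloxy-2-(3-benzyloxy-4-methoxyphenyl)-3-hydroxy-7-methoxychromen-4-one, via 3-lithioflavone 13 (not isolated), via lithium flavon-3-yl(trimethoxy)borate 14 (not isolated)
Conditions: LDA (1.5 equiv), THF, −78 °C; B(OMe)3, −78 → 0 °C; AcOH, 30% H2O2, 0 °C → rt
Reagents that add atoms: hydrogen peroxide, OO
Why: C3–H, the only vinylic proton α to the pyranone carbonyl, is removed by LDA at −78 °C (known C3 lithiation of flavones), the vinyllithium is trapped as the borate, and acidic peroxide oxidises C–B to C–OH (borylation–oxidation) without nucleophilic epoxidation of the enone.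

Step 9
Reactants: 15 5-benzyloxy-2-(3-benzyloxy-4-methoxyphenyl)-3-hydroxy-7-methoxychromen-4-one
Product: 16 5-benzyloxy-2-(3-benzyloxy-4-methoxyphenyl)-7-methoxy-4-oxochromen-3-yl hydrogen sulfate
Conditions: SO3·NEt3 (5 equiv), Et3N, DMF, 60 °C
Reagents that add atoms: sulfur trioxide–triethylamine complex, CC[N+](CC)(CC)S(=O)(=O)[O-]
Why: O-sulfonation of the only free hydroxyl with an amine–SO3 complex (standard flavonol sulfation); with the 5- and 3'-oxygens benzylated no site selection is needed, and excess reagent with warming should overcome the hydrogen bond of 3-OH to the C4 carbonyl.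

Step 10
Reactants: 16 5-benzyloxy-2-(3-benzyloxy-4-methoxyphenyl)-7-methoxy-4-oxochromen-3-yl hydrogen sulfate
Product: 17 ombuin 3-O-sulfate (5-hydroxy-2-(3-hydroxy-4-methoxyphenyl)-7-methoxy-4-oxochromen-3-yl hydrogen sulfate)
Conditions: H2 (1 atm), Pd(OH)2/C, MeOH–THF, rt; then Dowex 50W (H+), H2O–MeOH, 0 °C, lyophilise
Reagents that add atoms: none
Why: Catalytic hydrogenolysis cleaves both benzyl aryl ethers, while the aryl sulfate monoester salt, the tetrasubstituted C2=C3 bond and the methyl ethers are inert to H2/Pd; brief cold cation exchange then gives the acid form drawn.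

**Compound list**

1 | 5-methoxyresorcinol | COc1cc(O)cc(O)c1 | starting material
2 | 1-methoxy-3,5-bis(methoxymethoxy)benzene | COCOc1cc(OC)cc(OCOC)c1 | intermediate
3 | 2-lithio-5-methoxy-1,3-bis(methoxymethoxy)benzene | [Li]c1c(OCOC)cc(OC)cc1OCOC | intermediate (not isolated)
4 | 2-iodo-5-methoxy-1,3-bis(methoxymethoxy)benzene | COCOc1cc(OC)cc(OCOC)c1I | intermediate
5 | 2-iodo-5-methoxybenzene-1,3-diol | COc1cc(O)c(I)c(O)c1 | intermediate
6 | 3-benzyloxy-2-iodo-5-methoxyphenol | COc1cc(O)c(I)c(OCc2ccccc2)c1 | intermediate
7 | isovanillin | COc1ccc(C=O)cc1O | starting material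
8 | 3-benzyloxy-4-methoxybenzaldehyde | COc1ccc(C=O)cc1OCc1ccccc1 | intermediate
9 | 2-benzyloxy-4-ethynyl-1-methoxybenzene | C#Cc1ccc(OC)c(OCc2ccccc2)c1 | intermediate
10 | carbon monoxide | [C-]#[O+] | starting material
11 | 1-(2-benzyloxy-6-hydroxy-4-methoxyphenyl)-3-(3-benzyloxy-4-methoxyphenyl)prop-2-yn-1-one | COc1cc(O)c(C(=O)C#Cc2ccc(OC)c(OCc3ccccc3)c2)c(OCc2ccccc2)c1 | intermediate (not isolated)
12 | 5-benzyloxy-2-(3-benzyloxy-4-methoxyphenyl)-7-methoxychromen-4-one | COc1cc(OCc2ccccc2)c2c(=O)cc(-c3ccc(OC)c(OCc4ccccc4)c3)oc2c1 | intermediate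
13 | 5-benzyloxy-2-(3-benzyloxy-4-methoxyphenyl)-3-lithio-7-methoxychromen-4-one | COc1cc(OCc2ccccc2)c2c(=O)c([Li])c(-c3ccc(OC)c(OCc4ccccc4)c3)oc2c1 | intermediate (not isolated)
14 | lithium [5-benzyloxy-2-(3-benzyloxy-4-methoxyphenyl)-7-methoxy-4-oxochromen-3-yl]trimethoxyborate | COc1cc(OCc2ccccc2)c2c(=O)c([B-](OC)(OC)OC)c(-c3ccc(OC)c(OCc4ccccc4)c3)oc2c1.[Li+] | intermediate (not isolated)
15 | 5-benzyloxy-2-(3-benzyloxy-4-methoxyphenyl)-3-hydroxy-7-methoxychromen-4-one | COc1cc(OCc2ccccc2)c2c(=O)c(O)c(-c3ccc(OC)c(OCc4ccccc4)c3)oc2c1 | intermediate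
16 | 5-benzyloxy-2-(3-benzyloxy-4-methoxyphenyl)-7-methoxy-4-oxochromen-3-yl hydrogen sulfate (handled as triethylammonium salt) | COc1cc(OCc2ccccc2)c2c(=O)c(OS(=O)(=O)O)c(-c3ccc(OC)c(OCc4ccccc4)c3)oc2c1 | intermediate
17 | ombuin 3-O-sulfate | COc1cc(O)c2c(=O)c(OS(=O)(=O)O)c(-c3ccc(OC)c(O)c3)oc2c1 | target

**Step count**

Total: 10 steps. Longest linear sequence: 8 steps (1, 2, 3, 4, 7, 8, 9, 10); the alkyne branch (steps 5 and 6) joins at step 7.

**Steps most likely to fail, with fallbacks**

1. Step 7. The aroyl-palladium may be bypassed (direct alkynylation, then closure to a benzofuran) or intercepted by the amine, or oxidative addition at the doubly ortho-substituted C–I bond may be too slow. The fallback builds the ynone without palladium or CO; it sets out from 2 and 9 and returns at 12.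
   - Alkyne 9 is deprotonated (n-BuLi, THF, −78 °C) and acylated with N-methoxy-N-methylcarbamoyl chloride to give N-methoxy-N-methyl-3-(3-benzyloxy-4-methoxyphenyl)propiolamide F1.
   - Aryllithium 3, generated from 2 as in step 2, is added to F1 at −78 °C with acidic quench to give 3-(3-benzyloxy-4-methoxyphenyl)-1-[4-methoxy-2,6-bis(methoxymethoxy)phenyl]prop-2-yn-1-one F2.
   - HCl in MeOH removes both MOM groups to give 3-(3-benzyloxy-4-methoxyphenyl)-1-(2,6-dihydroxy-4-methoxyphenyl)prop-2-yn-1-one F3.
   - Et2NH in EtOH closes F3 by 6-endo addition (either phenol gives the same product, by symmetry) to 2-(3-benzyloxy-4-methoxyphenyl)-5-hydroxy-7-methoxychromen-4-one F4.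
   - Benzylation of the chelated 5-OH (BnBr, K2CO3, DMF, 70 °C) gives 12.

2. Step 8. The 3-lithio species may open by β-elimination of the ring oxygen to a phenoxide ynone, or borate trapping may be incomplete. The fallback oxidises without a carbanion; it sets out from 12 and returns at 15.
   - Dimethyldioxirane (acetone–CH2Cl2, 0 °C) epoxidises the C2=C3 bond to give racemic 5-benzyloxy-2-(3-benzyloxy-4-methoxyphenyl)-2,3-epoxy-7-methoxychroman-4-one F5 (cis-fused epoxide, necessarily).
   - Catalytic p-TsOH in CH2Cl2 opens the epoxide at C2 and, with loss of H3, gives flavonol 15.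

3. Step 9. Sulfation of the chelated, doubly flanked 3-OH may stall, and the ionic product may lose sulfate during purification. The fallback uses a neutral protected sulfate; it sets out from 15 and returns at 17.
   - 2,2,2-Trichloroethyl chlorosulfate with Et3N and DMAP in THF gives 5-benzyloxy-2-(3-benzyloxy-4-methoxyphenyl)-7-methoxy-4-oxochromen-3-yl 2,2,2-trichloroethyl sulfate F6, a diester that can be chromatographed on silica.
   - Pd/C with HCO2NH4 in MeOH (H2 admitted if the benzyl ethers lag) removes the trichloroethyl group and both benzyl ethers in one operation, giving 17 after the cold cation exchange of step 10.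

**Further compounds**

F1 | step 7 | N-methoxy-N-methyl-3-(3-benzyloxy-4-methoxyphenyl)propiolamide | CON(C)C(=O)C#Cc1ccc(OC)c(OCc2ccccc2)c1
F2 | step 7 | 3-(3-benzyloxy-4-methoxyphenyl)-1-[4-methoxy-2,6-bis(methoxymethoxy)phenyl]prop-2-yn-1-one | COCOc1cc(OC)cc(OCOC)c1C(=O)C#Cc1ccc(OC)c(OCc2ccccc2)c1
F3 | step 7 | 3-(3-benzyloxy-4-methoxyphenyl)-1-(2,6-dihydroxy-4-methoxyphenyl)prop-2-yn-1-one | COc1cc(O)c(C(=O)C#Cc2ccc(OC)c(OCc3ccccc3)c2)c(O)c1
F4 | step 7 | 2-(3-benzyloxy-4-methoxyphenyl)-5-hydroxy-7-methoxychromen-4-one | COc1cc(O)c2c(=O)cc(-c3ccc(OC)c(OCc4ccccc4)c3)oc2c1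
F5 | step 8 | 5-benzyloxy-2-(3-benzyloxy-4-methoxyphenyl)-2,3-epoxy-7-methoxychroman-4-one (racemic) | O=C1c2c(OCc3ccccc3)cc(OC)cc2OC2(c3ccc(OC)c(OCc4ccccc4)c3)OC12
F6 | step 9 | 5-benzyloxy-2-(3-benzyloxy-4-methoxyphenyl)-7-methoxy-4-oxochromen-3-yl 2,2,2-trichloroethyl sulfate | COc1cc(OCc2ccccc2)c2c(=O)c(OS(=O)(=O)OCC(Cl)(Cl)Cl)c(-c3ccc(OC)c(OCc4ccccc4)c3)oc2c1
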